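D is counted against X, and both come from the same L, so early on the share of D is a matter of rates, not of stocks.

- maple: L 1 mM; G 0.50 µM; J 0.47 µM; the very flask that is asked about, followed so far
- flask: L 1.0 mM; G 0.50 µM; J 0.47 µM; time 80 min

- maple (time / min: D / %, X / %, L / %): 1.33: 32, 7, 52; 4.00: 27, 9, 39; 8.00: 22, 13, 38; 12.0: 21, 22, 32; 15.0: 19, 23, 30

(standard deviation of a reading: 1.5 percentage points)

* share of D in D plus X at 2.0 s
* share of D in D plus X at 80 min

- reactions considered so far: L <-> D; L + G <-> X + G; L + G <-> E + G; G + J -> Q

Build the flask up. With L ⇌ D alone, the share of D is 100 percent. That step is fast: in the maple run D over L reads 0.615 at the first reading and 0.633 at the last. Take 3 time constants as spent by 1.33 min; that gives a relaxation of at least 2.26 /min and a forward constant of at least 0.859 /min.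

Now add G and J. J takes G one for one, leaving 6.00% of the catalyst as G. In the maple run X climbs with a pseudo-first-order constant of about 0.0308 /min, which you assign to that remnant. Both rates carry the same L, so L and time cancel. Divide them and scale to the whole charge of catalyst: 1.67, the full-catalyst split, which is the rate into D over the rate into X with every bit of catalyst as G. With a fraction f working, the split is that number over f, and the share is split over one plus split.

So you get a floor of 62.5% with G whole and 96.5% with J finished. The first reading comes far later than 2.0 s, so no reading shows how far J has taken G by then, and your reckoning stays with that span. Last comes E, which takes 28.0% of the charge by 15.0 min, but L has cancelled, so the split stays. Late the split stops serving: D relaxes with L much faster than 80 min, so the share becomes a ratio of stocks.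

The forecast gives 80% (55% to 97%) and 12% (7% to 28%), with the ground “G is probably still largely active”.

The flask gives 93.8% and 18.0%.

    L ⇌ D (K = 0.620, k = 0.0250 /s)
    L + G ⇌ X + G, rate k2*[L]*[G] forward; the back reaction follows from the equilibrium constant (K = 3.60, k = 23000 /M/s)
    L + G ⇌ E + G, rate k3*[L]*[G] forward; the back reaction follows from the equilibrium constant (K = 0.750, k = 1.10 × 10⁵ /M/s)
    G + J → Q (k = 3.50 × 10⁷ /M/s)

In the flask the half-life of D for going back, 0.29 min, is far shorter than 80 min, and D stands at 11.9% beside L at 19.2%. The slowest mode has a half-life of 24.5 min, also shorter than that time, and X at 54.3% lies below its 60.3% of 800 min. Early, 93.8% is a split of 15.1. Your 1.67 rested on a lower bound; from the constants above the full-catalyst split is 2.17, so on average about 14.4% of the catalyst worked over 2.0 s. In the neighbour flask with 2.8 × 10⁻⁴ mM of J, where 44.0% is left as G, that split reckons 83.2%, and the flask gives 81.8%.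

All runs are calculated for an exercise, noise included.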